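We must decide whether to spend our solid substrate on the flask, so we need its product at 2.5 d and what a longer wait could add.

| flask | solid substrate | partner | second reagent | capture agent | remark | time |
|---|---|---|---|---|---|---|
| dawn | 0.15 M | 0.071 M | 0.075 M | 0.015 M | run made earlier |  |
| autumn | 0.15 M | 0.11 M | 0.075 M | 0.015 M | run made earlier |  |
| spring | 0.15 M | 0.142 M | 0.075 M | 0.030 M | run made earlier |  |
| flask | 0.15 M | 0.142 M | 0.0750 M | 0.0150 M |  | 2.5 d |

| run | time / h | product / % |
|---|---|---|
| dawn | 3.00 | 1 |
| dawn | 6.00 | 1 |
| dawn | 15.0 | 7 |
| dawn | 40.0 | 19 |
| autumn | 3.00 | 0 |
| autumn | 6.00 | 3 |
| autumn | 15.0 | 9 |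
| autumn | 40.0 | 28 |
| spring | 10.0 | 6 |
| spring | 20.0 | 14 |
| spring | 25.0 | 21 |
| spring | 40.0 | 31 |

(each reading ± 1.5 percentage points)

- given per volume of solution although it is solid: solid substrate
- what was read earlier has a scatter of 1.5 percentage points, one standard deviation
- at the start none of the solid substrate is in solution
- what has only dissolved of solid substrate counts as not reacted

1. how much product there is at 2.5 d, in percent of the solid substrate charged
2. amount of product if the flask were left three thousand times as long, in percent of the solid substrate charged

The bench habit is a ruler through the spring run, which has the partner charge of the flask, though it carries twice the capture agent of the flask. From 6% at 10.0 h to 31% at 40.0 h, the line reaches 47.7% at 2.5 d.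

The flask charges less second reagent than partner or solid substrate. If the reaction runs one to one, which no run proves, second reagent is the limiting reagent, and the ratio [second reagent]/[solid substrate] as charged gives 50.0%, the product ceiling: the most product, as a share of the solid substrate charged, that this charge allows. The ruler has used nearly all of that ceiling.

So we count the fraction of second reagent left, one minus product over ceiling. The spring readings, with their scatter, put it at 88.0% at 10.0 h and 38.0% at 40.0 h. Assuming equal times multiply it by equal factors, we estimate 21.7% left in the flask at 2.5 d, so our own estimate of its product is 39.1%.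

The forecast is higher than ours, at 41%, with 50% for the long wait: “This cap is inferred, since no run has reached it.”

The flask gives 42.1% and, after the long wait, 50.0%.

    open intermediate + capture agent → trapped intermediate (k = 0.00330 L mol⁻¹ min⁻¹)
    second reagent + open intermediate → product (k = 0.0570 L mol⁻¹ min⁻¹)
    starting material + partner → open intermediate (k = 0.00530 L mol⁻¹ min⁻¹)
    solid substrate ⇌ starting material, rate k4*(cs4 - [starting material]) while solid is left; crystals form when [starting material] > cs4 (solubility = 0.0540 M, k = 0.00340 min⁻¹)

We reckoned 21.7% of the second reagent left, and the flask keeps 16% of its charge at 2.50 d; the ceiling times the fraction used is 42.0%. The same flask with 0.030 M of second reagent has a ceiling of 20.0%. It keeps 0.904% of its second reagent at 2.50 d, which reckons to 19.8%, and it holds 19.8% of product.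

The runs were computed for an exercise; noise was put on by code.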